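**Retrosynthetic overview**

1. Last bonds: the C11 acid is unveiled from a 2-(trimethylsilyl)ethyl ester (the axial, neopentyl C11 ester cannot be saponified beside the trienoate), and the 6β-ester is cut to the 6β-alcohol and (2E,4E,6E)-octatrienoic acid (sorbaldehyde + malonic acid).
2. C12 aldehyde from a Weinreb amide; 6β-OH from the 6-ketone; 9β-OH with the C7=C8 alkene from a suprafacial selenoxide [2,3]-shift of a 7β-selenide, itself from the 6α,7α-epoxide of a ring B 6,8-diene; C12 from carbonylation of the C8 enol triflate.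
3. Rings A and B from one proton-initiated cationic bicyclisation (C4–C5 and C9–C10) of the β-keto ester made from geranylacetone and dimethyl carbonate.
4. Feature used: rings A and B (C1–C10) with the C4 gem-dimethyl group, the trans C5/C10 fusion carrying the C10 methyl, and the C11 carbon on C9 are the chair–chair fold of an (E)-geranyl chain ending in a β-keto ester (C4 = isopropylidene carbon, C5=C10 = central alkene, C9 = carbon between the two carbonyls).
5. Ring order: ring A, then ring B, in the same cascade; no other ring is formed.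

Key step: step 2

Remark on numbering: drimane numbering is used (decalin C1–C10, C11 on C9, C12 on C8); β is the face of the C10 methyl.
Remark on the target: it is taken as the open 11-acid/12-aldehyde form as drawn; the 12-hydroxy-11,12-olide ring tautomer would require the axial 9α-carboxyl to bend into the C7=C8 plane and is expected to be the minor form.
Remark on the starting material: geranylacetone is taken as the pure (E)-isomer, since the alkene geometry fixes the ring fusion.

**Route**

Step 1
Reactants: 1 (E)-geranylacetone; 2 dimethyl carbonate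
Product: 3 methyl (6E)-7,11-dimethyl-3-oxododeca-6,10-dienoate
Conditions: NaH (2.2 equiv), THF, reflux; then AcOH, H2O
Reagents that add atoms: none
Why: Claisen-type carboxylation of the ketone enolate with dimethyl carbonate occurs at the methyl terminus and is driven by irreversible deprotonation of the β-keto ester formed; no stereocentre arises and the 6E alkene is untouched.

Step 2
Reactants: 3 methyl (6E)-7,11-dimethyl-3-oxododeca-6,10-dienoate
Product: 4 methyl (5S,9R,10S)-8-oxo-12-nordriman-11-oate
Conditions: SnCl4 (1.0 equiv) premixed with (R)-2-(2-fluorobenzyloxy)-2'-hydroxy-1,1'-binaphthyl (1.1 equiv), CH2Cl2, −78 °C, slow addition of 3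
Reagents that add atoms: none
Why: Proposed new method: the SnCl4-bound binaphthol monoether is a chiral Lewis-acid-assisted Brønsted acid whose proton adds to C3 of the terminal trisubstituted alkene while the C5=C10 alkene and then the enol carbon C9 add in a cationic cascade, the closest known reactions being the ligand-free SnCl4 bicyclisation of this keto ester and the enantioselective proton-initiated cyclisation of homo(poly)prenyl arenes and alcohols with the same chiral acid. Ring A closes 6-endo at the C4 cation (C4–C5) and ring B closes 6-endo at the C10 cation with the enol double bond inside the ring (C9–C10), both by antiperiplanar addition in a chair–chair fold. C5 and C10 follow from the E geometry of the central alkene (trans fusion, 5α-H, 10β-methyl), their absolute sense from the enantioface of the terminal alkene chosen by the chiral acid (the R ligand is expected to give the 5S,10S series by analogy, otherwise its enantiomer is used), and C9 settles to the equatorial β-ester by enolisation. The step needs initiation at the terminal alkene only and enantioface selection: the first is secured because that alkene is the most basic site and the enol is the best terminator, the second is at risk because the chelating keto ester can pull SnCl4 off the ligand and open a racemic path, hence the preformed acid, low temperature and slow addition.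

Step 3
Reactants: 4 methyl (5S,9R,10S)-8-oxo-12-nordriman-11-oate
Product: 5 2-(trimethylsilyl)ethyl (5S,9R,10S)-8-oxo-12-nordriman-11-oate
Conditions: 2-(trimethylsilyl)ethanol (5 equiv), DMAP (0.3 equiv), toluene, reflux, 4 Å sieves (removal of MeOH)
Reagents that add atoms: 2-(trimethylsilyl)ethanol C[Si](C)(C)CCO
Why: Transesterification of a β-keto ester (DMAP-catalysed, through the acylketene that the C9 hydrogen allows) exchanges methanol for a fluoride-cleavable group without touching any other site, and C9 re-equilibrates to the equatorial β-ester.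

Step 4
Reactants: 5 2-(trimethylsilyl)ethyl keto ester
Product: 6 2-(trimethylsilyl)ethyl 8-(trifluoromethanesulfonyloxy)-12-nordrim-8-en-11-oate (5α-H, 10β-Me)
Conditions: Tf2O, iPr2NEt, CH2Cl2, −78 °C → 0 °C
Reagents that add atoms: trifluoromethanesulfonic anhydride O=S(=O)(OS(=O)(=O)C(F)(F)F)C(F)(F)F
Why: O-sulfonylation of the enol of the β-keto ester (enol triflate formation) fixes the conjugated C8=C9 double bond; C9 becomes trigonal and C5 and C10 are untouched.

Step 5
Reactants: 6 enol triflate
Product: 7 2-(trimethylsilyl)ethyl 12-[methoxy(methyl)amino]-12-oxodrim-8-en-11-oate (5α-H, 10β-Me)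
Conditions: Pd(OAc)2 (5 mol%), 1,3-bis(diphenylphosphino)propane (6 mol%), CO (1 atm), MeNH(OMe)·HCl, Et3N, DMF, 60 °C
Reagents that add atoms: carbon monoxide [C-]#[O+]; N,O-dimethylhydroxylamine hydrochloride CNOC.Cl
Why: Palladium-catalysed aminocarbonylation of the vinyl triflate (oxidative addition to zerovalent palladium, CO insertion, capture of the acylpalladium by the hydroxylamine) installs C12 as a Weinreb amide that is inert to the coming oxidations and reducible to the aldehyde later.

Step 6
Reactants: 7 Weinreb amide ester (drim-8-ene)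
Product: 9 2-(trimethylsilyl)ethyl 12-[methoxy(methyl)amino]-12-oxodrima-6,8-dien-11-oate (5α-H, 10β-Me), via 7α-bromide 8 (not isolated)
Conditions: NBS (1.05 equiv), AIBN (cat.), PhCF3, 80 °C; then DBU (3 equiv), 80 °C
Reagents that add atoms: none
Why: Wohl–Ziegler bromination can only take place at C7, the single allylic CH2 of the C8=C9 alkene (axial α-attack expected), and anti E2 loss of HBr with the axial 6β-H under DBU should give the ring B 6,8-diene (bromination–dehydrobromination).

Step 7
Reactants: 9 ring B 6,8-diene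
Product: 10 2-(trimethylsilyl)ethyl 6α,7α-epoxy-12-[methoxy(methyl)amino]-12-oxodrim-8-en-11-oate
Conditions: mCPBA (1.5 equiv), CH2Cl2, 0 °C → rt
Reagents that add atoms: 3-chloroperoxybenzoic acid OOC(=O)c1cccc(Cl)c1
Why: Prilezhaev epoxidation picks the C6=C7 alkene, the only one that carries no acyl group, and should come from the α face because the 4β- and 10β-methyl groups flank the β face of C6, which sets C6 and C7.

Step 8
Reactants: 10 6α,7α-epoxide
Product: 11 2-(trimethylsilyl)ethyl 6α-hydroxy-12-[methoxy(methyl)amino]-12-oxo-7β-(phenylselanyl)drim-8-en-11-oate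
Conditions: (PhSe)2 (0.6 equiv), NaBH4 (1.2 equiv), EtOH, 0 °C → rt
Reagents that add atoms: diphenyl diselenide c1ccccc1[Se][Se]c1ccccc1
Why: SN2 opening of the vinyl epoxide by phenylselenolate at the allylic carbon C7 (attack at C6 from the β face is blocked by the two syn-axial methyl groups) inverts C7 and should give the trans 6α-hydroxy-7β-selenide.

Step 9
Reactants: 11 6α-hydroxy-7β-selenide
Product: 14 2-(trimethylsilyl)ethyl 6α,9β-dihydroxy-12-[methoxy(methyl)amino]-12-oxodrim-7-en-11-oate, via selenoxide 12 (not isolated), via selenenate 13 (not isolated)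
Conditions: 30% H2O2, pyridine, CH2Cl2, 0 °C → rt
Reagents that add atoms: hydrogen peroxide OO
Why: Oxidation to the allylic selenoxide is followed by a suprafacial [2,3]-sigmatropic shift (selenoxide–selenenate rearrangement) that carries oxygen from the β face of C7 to the β face of C9 and moves the alkene to C7=C8, the selenenate then being cleaved in the oxidising medium, so C9 is set as 9β-OH/9α-ester by chirality transfer from C7, while syn elimination has only the carbinol hydrogen at C6 available, a direction hydroxy selenoxides avoid.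

Step 10
Reactants: 14 6α,9β-diol
Product: 15 2-(trimethylsilyl)ethyl 9β-hydroxy-12-[methoxy(methyl)amino]-6,12-dioxodrim-7-en-11-oate
Conditions: Dess–Martin periodinane, CH2Cl2, rt
Reagents that add atoms: none
Why: Dess–Martin oxidation converts the secondary allylic 6α-alcohol into the enone, while the tertiary 9-hydroxyl cannot be oxidised and, with a chromium-free oxidant, is not transposed.

Step 11
Reactants: 15 6-ketone
Product: 16 2-(trimethylsilyl)ethyl 6β,9β-dihydroxy-12-[methoxy(methyl)amino]-12-oxodrim-7-en-11-oate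
Conditions: NaBH4, CeCl3·7H2O, MeOH, −40 °C
Reagents that add atoms: none
Why: Luche reduction gives 1,2-reduction of the enone, and hydride should come from the α face because the β face of C6 is screened by the syn-axial 4β- and 10β-methyl groups, so the axial 6β-alcohol is set; amide and ester are inert to NaBH4 at this temperature.

Step 12
Reactants: 16 6β,9β-diol Weinreb amide
Product: 17 2-(trimethylsilyl)ethyl 6β,9β-dihydroxy-12-oxodrim-7-en-11-oate (enal)
Conditions: iBu2AlH (4 equiv), CH2Cl2, −78 °C; aq. KNaC4H4O6 (Rochelle salt) work-up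
Reagents that add atoms: none
Why: Weinreb amide reduction stops at the aldehyde because the aluminium-chelated tetrahedral intermediate survives until work-up, while the axial, neopentyl C11 ester between the quaternary C10 and the fully substituted C9 is much slower and the two hydroxyls are only deprotonated.

Step 13
Reactants: 18 sorbaldehyde, (2E,4E)-hexa-2,4-dienal; 19 malonic acid
Product: 21 (2E,4E,6E)-octa-2,4,6-trienoic acid, via dienylidenemalonic acid 20 (not isolated)
Conditions: pyridine, piperidine (cat.), 90 °C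
Reagents that add atoms: none
Why: Knoevenagel–Doebner condensation with decarboxylation gives the thermodynamically favoured 2E acid and leaves the 4E,6E diene of sorbaldehyde unchanged.

Step 14
Reactants: 17 6β,9β-diol enal; 21 (2E,4E,6E)-octa-2,4,6-trienoic acid
Product: 23 2-(trimethylsilyl)ethyl 9β-hydroxy-6β-[(2E,4E,6E)-octa-2,4,6-trienoyloxy]-12-oxodrim-7-en-11-oate, via mixed anhydride 22 (not isolated)
Conditions: 21, 2,4,6-trichlorobenzoyl chloride, Et3N, THF, rt; then 17, DMAP, toluene, rt → 40 °C
Reagents that add atoms: none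
Why: Yamaguchi esterification with DMAP as acyl-transfer catalyst acylates the hindered axial 6β-hydroxyl, the only acylable one since the 9-hydroxyl is tertiary and flanked by fully substituted carbons; no stereocentre is touched.

Step 15
Reactants: 23 acylated 2-(trimethylsilyl)ethyl ester
Product: 24 (5S,6R,9R,10S)-9β-hydroxy-6β-[(2E,4E,6E)-octa-2,4,6-trienoyloxy]-12-oxodrim-7-en-11-oic acid (target, CNP0234478.3)
Conditions: Bu4NF (1.5 equiv), THF, 0 °C → rt; then AcOH
Reagents that add atoms: none
Why: Fluoride attacks silicon and the 2-(trimethylsilyl)ethyl ester fragments to the carboxylate, ethene and Me3SiF (fluoride-induced β-elimination), a cleavage that does not pass through the hindered C11 carbonyl and should leave the trienoate, the enal and the tertiary alcohol alone.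

**Compound list**

1 | (E)-geranylacetone, (5E)-6,10-dimethylundeca-5,9-dien-2-one | CC(=O)CC/C=C(\C)CCC=C(C)C | starting material
2 | dimethyl carbonate | COC(=O)OC | starting material
3 | methyl (6E)-7,11-dimethyl-3-oxododeca-6,10-dienoate | COC(=O)CC(=O)CC/C=C(\C)CCC=C(C)C | intermediate
4 | methyl (5S,9R,10S)-8-oxo-12-nordriman-11-oate (5α-H, 9α-H, 10β-Me) | C1CC(=O)[C@H](C(=O)OC)[C@@]2(C)CCCC(C)(C)[C@H]12 | intermediate
5 | 2-(trimethylsilyl)ethyl (5S,9R,10S)-8-oxo-12-nordriman-11-oate | C1CC(=O)[C@H](C(=O)OCC[Si](C)(C)C)[C@@]2(C)CCCC(C)(C)[C@H]12 | intermediate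
6 | 2-(trimethylsilyl)ethyl 8-(trifluoromethanesulfonyloxy)-12-nordrim-8-en-11-oate (5α-H, 10β-Me) | C1CC(OS(=O)(=O)C(F)(F)F)=C(C(=O)OCC[Si](C)(C)C)[C@@]2(C)CCCC(C)(C)[C@H]12 | intermediate
7 | 2-(trimethylsilyl)ethyl 12-[methoxy(methyl)amino]-12-oxodrim-8-en-11-oate (5α-H, 10β-Me) | C1CC(C(=O)N(C)OC)=C(C(=O)OCC[Si](C)(C)C)[C@@]2(C)CCCC(C)(C)[C@H]12 | intermediate
8 | 2-(trimethylsilyl)ethyl 7α-bromo-12-[methoxy(methyl)amino]-12-oxodrim-8-en-11-oate (not isolated) | C1[C@@H](Br)C(C(=O)N(C)OC)=C(C(=O)OCC[Si](C)(C)C)[C@@]2(C)CCCC(C)(C)[C@H]12 | intermediate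
9 | 2-(trimethylsilyl)ethyl 12-[methoxy(methyl)amino]-12-oxodrima-6,8-dien-11-oate (5α-H, 10β-Me) | C1=CC(C(=O)N(C)OC)=C(C(=O)OCC[Si](C)(C)C)[C@@]2(C)CCCC(C)(C)[C@H]12 | intermediate
10 | 2-(trimethylsilyl)ethyl 6α,7α-epoxy-12-[methoxy(methyl)amino]-12-oxodrim-8-en-11-oate | O1[C@H]2[C@@H]1C(C(=O)N(C)OC)=C(C(=O)OCC[Si](C)(C)C)[C@@]3(C)CCCC(C)(C)[C@H]23 | intermediate
11 | 2-(trimethylsilyl)ethyl 6α-hydroxy-12-[methoxy(methyl)amino]-12-oxo-7β-(phenylselanyl)drim-8-en-11-oate | O[C@H]1[C@H]([Se]c3ccccc3)C(C(=O)N(C)OC)=C(C(=O)OCC[Si](C)(C)C)[C@@]2(C)CCCC(C)(C)[C@H]12 | intermediate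
12 | 7β-selenoxide of 11 (not isolated) | O[C@H]1[C@H]([Se](=O)c3ccccc3)C(C(=O)N(C)OC)=C(C(=O)OCC[Si](C)(C)C)[C@@]2(C)CCCC(C)(C)[C@H]12 | intermediate
13 | 9β-O-phenylselenenate of 14 (not isolated) | O[C@H]1C=C(C(=O)N(C)OC)[C@@](O[Se]c3ccccc3)(C(=O)OCC[Si](C)(C)C)[C@@]2(C)CCCC(C)(C)[C@H]12 | intermediate
14 | 2-(trimethylsilyl)ethyl 6α,9β-dihydroxy-12-[methoxy(methyl)amino]-12-oxodrim-7-en-11-oate | O[C@H]1C=C(C(=O)N(C)OC)[C@@](O)(C(=O)OCC[Si](C)(C)C)[C@@]2(C)CCCC(C)(C)[C@H]12 | intermediate
15 | 2-(trimethylsilyl)ethyl 9β-hydroxy-12-[methoxy(methyl)amino]-6,12-dioxodrim-7-en-11-oate | O=C1C=C(C(=O)N(C)OC)[C@@](O)(C(=O)OCC[Si](C)(C)C)[C@@]2(C)CCCC(C)(C)[C@H]12 | intermediate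
16 | 2-(trimethylsilyl)ethyl 6β,9β-dihydroxy-12-[methoxy(methyl)amino]-12-oxodrim-7-en-11-oate | O[C@@H]1C=C(C(=O)N(C)OC)[C@@](O)(C(=O)OCC[Si](C)(C)C)[C@@]2(C)CCCC(C)(C)[C@H]12 | intermediate
17 | 2-(trimethylsilyl)ethyl 6β,9β-dihydroxy-12-oxodrim-7-en-11-oate | O[C@@H]1C=C(C=O)[C@@](O)(C(=O)OCC[Si](C)(C)C)[C@@]2(C)CCCC(C)(C)[C@H]12 | intermediate
18 | sorbaldehyde, (2E,4E)-hexa-2,4-dienal | C/C=C/C=C/C=O | starting material
19 | malonic acid | OC(=O)CC(=O)O | starting material
20 | 2-[(2E,4E)-hexa-2,4-dien-1-ylidene]malonic acid (not isolated) | C/C=C/C=C/C=C(C(=O)O)C(=O)O | intermediate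
21 | (2E,4E,6E)-octa-2,4,6-trienoic acid | C/C=C/C=C/C=C/C(=O)O | intermediate
22 | (2E,4E,6E)-octa-2,4,6-trienoic 2,4,6-trichlorobenzoic anhydride (not isolated) | C/C=C/C=C/C=C/C(=O)OC(=O)c1c(Cl)cc(Cl)cc1Cl | intermediate
23 | 2-(trimethylsilyl)ethyl 9β-hydroxy-6β-[(2E,4E,6E)-octa-2,4,6-trienoyloxy]-12-oxodrim-7-en-11-oate | C/C=C/C=C/C=C/C(=O)O[C@@H]1C=C(C=O)[C@@](O)(C(=O)OCC[Si](C)(C)C)[C@@]2(C)CCCC(C)(C)[C@H]12 | intermediate
24 | (5S,6R,9R,10S)-9β-hydroxy-6β-[(2E,4E,6E)-octa-2,4,6-trienoyloxy]-12-oxodrim-7-en-11-oic acid | C/C=C/C=C/C=C/C(=O)O[C@@H]1C=C(C=O)[C@@](O)(C(=O)O)[C@@]2(C)CCCC(C)(C)[C@H]12 | target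

**Step count**

Total: 15 steps. Longest linear sequence: 14 steps (steps 1–12, 14, 15); step 13 is a one-step side branch.

**Steps most likely to fail**

Step 2 (proposed new method). The chelating β-keto ester may displace the chiral ligand from tin, so that a ligand-free proton source cyclises the substrate without enantiocontrol; part of the material may also stop at the monocyclic stage. The fallback sets out from 3 and returns at 4. The ligand-free cyclisation of 3 (SnCl4, CH2Cl2, 0 °C → rt), known in racemic form, should give 4 together with its mirror image, ent-keto ester F1. Condensation of the pair with (S)-1-phenylethylamine (AcOH cat., toluene, water removal) should give two diastereomeric enamino esters, the 5S,10S enamino ester F2 and the 5R,10R enamino ester F3, which are separated by chromatography or crystallisation. Hydrolysis of F2 (aq. oxalic acid, THF) returns enantiopure 4.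

Step 8. The selenolate may open the epoxide at the wrong carbon, or the borohydride-derived reagent may reduce or add to the electron-poor alkene, so that the 7β-selenide is not formed cleanly. The fallback sets out from 7 and returns at 15. The bromination of step 6 is stopped before the base is added and the 7α-bromide 8 is isolated. Displacement with PhSeNa (from (PhSe)2 and NaBH4, EtOH–THF, 0 °C) with inversion should give the 7β-selenide lacking C6 oxygen F4. Oxidation (H2O2, pyridine) and the same [2,3]-shift should give the 9β-hydroxy-7-ene F5. Allylic oxidation of the C6 methylene (Rh2(cap)4 cat., cap = caprolactamate, tBuOOH, K2CO3, CH2Cl2) then gives ketone 15.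

Step 15. Fluoride may act as a base on the acylated enal, leading to loss of the 6-acyl group, epimerisation at C6 through the dienolate, or retro-aldol-type opening of the C8–C9 bond. The fallback sets out from 17 and returns at 24. The silylethyl ester is cleaved first (Bu4NF, THF), while no acyl group is present, to give the dihydroxy aldehyde acid F6. Alkylation of the carboxylate (allyl bromide, KHCO3, DMF) gives the allyl ester F7; this group can be used only now because the single palladium-catalysed carbonylation lies behind. Yamaguchi acylation with mixed anhydride 22, as in step 14, gives the acylated allyl ester F8. Neutral deallylation (Pd(PPh3)4 cat., PhSiH3, CH2Cl2, rt) then gives 24.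

Further compounds
F1 | step 2 | methyl (5R,9S,10R)-8-oxo-12-nordriman-11-oate (enantiomer of 4) | C1CC(=O)[C@@H](C(=O)OC)[C@]2(C)CCCC(C)(C)[C@@H]12
F2 | step 2 | methyl (5S,10S)-8-{[(1S)-1-phenylethyl]amino}-12-nordrim-8-en-11-oate | C1CC(N[C@@H](C)c3ccccc3)=C(C(=O)OC)[C@@]2(C)CCCC(C)(C)[C@H]12
F3 | step 2 | methyl (5R,10R)-8-{[(1S)-1-phenylethyl]amino}-12-nordrim-8-en-11-oate | C1CC(N[C@@H](C)c3ccccc3)=C(C(=O)OC)[C@]2(C)CCCC(C)(C)[C@@H]12
F4 | step 8 | 2-(trimethylsilyl)ethyl 12-[methoxy(methyl)amino]-12-oxo-7β-(phenylselanyl)drim-8-en-11-oate | C1[C@H]([Se]c3ccccc3)C(C(=O)N(C)OC)=C(C(=O)OCC[Si](C)(C)C)[C@@]2(C)CCCC(C)(C)[C@H]12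
F5 | step 8 | 2-(trimethylsilyl)ethyl 9β-hydroxy-12-[methoxy(methyl)amino]-12-oxodrim-7-en-11-oate | C1C=C(C(=O)N(C)OC)[C@@](O)(C(=O)OCC[Si](C)(C)C)[C@@]2(C)CCCC(C)(C)[C@H]12
F6 | step 15 | 6β,9β-dihydroxy-12-oxodrim-7-en-11-oic acid | O[C@@H]1C=C(C=O)[C@@](O)(C(=O)O)[C@@]2(C)CCCC(C)(C)[C@H]12
F7 | step 15 | allyl 6β,9β-dihydroxy-12-oxodrim-7-en-11-oate | O[C@@H]1C=C(C=O)[C@@](O)(C(=O)OCC=C)[C@@]2(C)CCCC(C)(C)[C@H]12
F8 | step 15 | allyl 9β-hydroxy-6β-[(2E,4E,6E)-octa-2,4,6-trienoyloxy]-12-oxodrim-7-en-11-oate | C/C=C/C=C/C=C/C(=O)O[C@@H]1C=C(C=O)[C@@](O)(C(=O)OCC=C)[C@@]2(C)CCCC(C)(C)[C@H]12
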